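(The numbers in the tables were generated by integration from invented constants; the scatter is artificial.)

**Early readings.** Start at early times, where Tuesday's run has made 8.6% Q at 0.500 d. L is an enzyme that turns D into Q, and the question is how the rate answers to the L charged.

| flask | D | L | remark |
|---|---|---|---|
| Tuesday's | 0.076 M | 7.5 µM | run made earlier |
| Friday's | 0.076 M | 11 µM | run made earlier |
| Sunday's | 0.038 M | 15 µM | run made earlier |
| flask | 0.076 M | 15 µM |  |

- Tuesday's (time / d: Q / %, D / %): 0.500: 8.6, 91.1; 1.25: 19.5, 82.2; 2.50: 30.2, 69.0; 4.00: 42.2, 58.8
- Friday's (time / d: Q / %, D / %): 0.333: 7.9, 92.0; 0.833: 17.9, 82.9; 1.67: 28.8, 71.5; 4.00: 48.9, 50.5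
- Sunday's (time / d: Q / %, D / %): 0.333: 5.6, 94.5; 0.833: 11.8, 89.3; 1.67: 19.5, 81.4; 4.00: 32.4, 67.6

(each reading ± 0.5 percentage points)

* apparent order in L when 20% of the D are converted (percent change of the rate of making Q for one percent more L charged)



**Main step.** First take the main step by itself: every L charged works, so the order in L is 1. From Tuesday's run to Friday's the charge of L grows by a factor 1.47, and the rate should grow by the same factor.

**Equal conversion.** Now add what the readings show. Compare Tuesday's and Friday's runs, which have the same charge of D, at close conversions. Tuesday's run makes 19.5% Q in 1.25 d, Friday's 17.9% in 0.833 d. The mean rate therefore grows by a factor 1.38, less than the factor of the charge. Define n, the logarithm of the rate ratio divided by the logarithm of the charge ratio at equal conversion: it reads 0.836. With a scatter of 0.5 percentage points, its second digit stays open.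

**The rest.** Sunday's run has half the D, so it stays out of n. The flask has Tuesday's D and 15 µM of L. Scale Tuesday's time with n: 20% conversion in the flask should come at 0.718 d. Commit to n for the flask; the forecast stands lower at 0.72, saying “the order is sub-linear, probably falling with L”.

**The flask.** The flask gives 0.80, which is 0.0383 under n, and reaches 20% conversion at 0.738 d.

    2 L ⇌ G (K = 30800 M⁻¹, k = 2140 M⁻¹ h⁻¹)
    D + L → Q + L, rate k2*[D]^3*[L]/(1 + ([D]/Kh2)^3) (0.0679 M, k = 4.87 × 10⁵ M⁻³ h⁻¹)

G is an off-cycle form of the enzyme. In the flask at 5.00 d, 2 L and G relax with a half-life of 0.192 d, both ways together, shorter than the 2.58 d of the slowest mode of the whole flask at that moment. At 20% conversion of the flask's D, G holds 34.6% of the catalyst and L 65.4%, and at 9.29 d, at 70 percent conversion, L holds 63.2%.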